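## Structural features

The target is a 2,3-dihydro-1-benzofuran: a dihydrofuran ring (O1, C2, C3, C3a, C7a) fused to benzene ring A (C3a, C4, C5, C6, C7, C7a), which carries a free phenol on C6 and an (E)-3,5-dihydroxystyryl arm on C5. C2 bears a 3,4-dihydroxyphenyl group (ring B) and C3 a 3,5-dihydroxyphenyl group (ring C). C2 and C3 are the only stereocentres; they are adjacent, both S, and the two aryl groups are trans. Six phenols on electron-rich rings, an (E)-stilbene and the C2–O1 bond (a benzylic aryl ether that can ionise to a para-quinone-methide-type cation) make the free compound sensitive to oxidants, strong acid and light, so the phenols stay masked to the end and the stilbene is made late. C3 is a diarylmethine and keeps its configuration only while no carbanion-stabilising group sits next to it. The real difficulty is twofold: fixing the trans C2/C3 pair in one absolute sense, and obtaining ring A with its substitution (C3a and O1 of the furan, the C5 carbon arm, the C6 oxygen) without electrophilic substitution, which could not tell three electron-rich arenes apart. The feature exploited is the oxygen pattern of ring A: O1 on C7a and the hydroxyl on C6 are meta with C7–H between them, the 3-alkoxyphenol pattern formed when a vinylketene combines with an alkoxyalkyne. If the alkoxy oxygen is the C2 oxygen itself, the event that builds ring A also closes the dihydrofuran, and C2 and C3 can be set beforehand on an open chain.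

## Logic of the disconnections

35 to 34: the six O–CH3 bonds are added retrosynthetically. Free phenols would not survive the organometallic, hydride, oxidation and photochemical steps, whereas methyl ethers pass through all of them. The demand is a final ether cleavage that spares the stilbene and the C2–O1 bond.

34 to 32 and 33: the stilbene C=C is cut. This keeps the light- and acid-sensitive alkene out of every earlier step, in particular the irradiation, and joins two fragments of similar size. The forward olefination must be E-selective and must tolerate the free C6 phenol.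

32 to 31 to 30: no skeletal bond is cut; the formyl carbon on C5 is traced back to a silyl-protected carbinol. Only the carbinol level tolerates the organolithium, amide-base and ketene chemistry upstream. The demand is a benzylic oxidation that stops at the aldehyde next to a free phenol.

30 to 25 (through 29, 28, 27 and 26): C5–C6, C6–C7, C3a–C7a and C3a–C4 are cut. Both rings disappear and an open chain remains that holds only the two stereocentres, a diazo ketone, an (E)-alkene and an ethynyl ether. The forward cascade must beat hydride shift and ketene dimerisation and must join ketene and alkyne in one orientation.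

25 to 23: the C=N2 unit on the future C3a is removed. The diazo group tolerates neither organolithium reagents nor oxidants, so it is introduced last. The demand is activation of the single α′ methylene without touching the ≡C–H or the stereocentre beside it.

23 to 22 to 14 and 18: the bond between the carbonyl carbon (future C6) and the alkene carbon (future C4) is cut; this bond exists only until the Wolff shift moves the alkenyl group to C3a. At the same point the ethynyl ether is traced back to an (E)-1,2-dichlorovinyl ether, because a free ≡C–H and an alkenyllithium cannot coexist. The demand is carbonyl addition faster than attack on the vinyl ether, then clean unmasking in the same flask.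

18 to 16 to 15: the C–I and Si–O bonds are cut. The gain is a three-carbon (E)-alkenyl donor from a commercial alkyne. The demand is syn, terminal hydrometalation.

14 to 13 to 12 to 11 to 10 to 9: no C–C bond is cut; the O–C(sp2) bond of the vinyl ether (12 to 11), a silyl ether and two oxidation levels are adjusted. This ties the chain to one ring compound, 9, in which both stereocentres sit in a five-membered lactone. The demand is differentiation of a primary from a hindered secondary benzylic hydroxyl.

9 to 5 and 6 (through 8 and 7): the bond from C3 to ring C is cut. A 1,4-addition anti to ring B lets the C2 centre set the C3 centre. The demand is conjugate addition faster than deprotonation of 5 at its acidic C5–H.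

5 to 3 to 1 and 2: the future C2–C3 bond (carbinol carbon to alkyne carbon) and the lactone C–O bond are cut. One catalytic asymmetric alkynylation of a commercial aldehyde then supplies all the absolute stereochemistry. The demand is high enantioselectivity with an electron-rich aryl aldehyde and a Z-selective semi-reduction.

## Other disconnections considered

Alternative 1: The cut is C3–C3a, the dihydrofuran being derived from a six-membered pyranone by ring contraction. In the forward step the diazo ketone A2 would be irradiated in methanol: loss of N2 with shift of the aryl carbon from the carbonyl carbon to C3 gives a ketene that methanol traps, forming ester A1.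
- In its favour: ring A is bought, not built; bromine and methoxy fix C5 and C6 without any regiochemical question; photochemical Wolff ring contraction of cyclic α-diazo ketones is an established reaction class. On precedent for the key step this alternative is the better of the two.
- Against it here: A1 carries an ester where the target has ring C, so a whole 3,5-dioxygenated benzene ring must still be grown from one carboxyl carbon. The base-mediated diazo transfer that leads to A2 and the later equilibration of the C3 ester to trans both pass through C3 carbanions with O1 in the β-position, so retro-oxa-Michael opening could erase the C2 centre. The ketene is protonated without facial control, so C3 is set only by equilibration. A seventh methyl ether (on C6) must be cleaved at the end, and the bromide needs a separate C–C coupling.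
- Comparison: on structure, the alternative is more convergent for ring A, while the chosen plan makes ring A and the furan in one step with both aryl groups and both stereocentres already in place. On mechanism, the alternative is precedented and the chosen step is new, but the chosen plan keeps C2 and C3 away from base after step 3. On step economy, A1 should be reached in fewer steps than 30, which is a point for the alternative, but the distance from A1 to the target is longer, so the totals should be similar.

Alternative 2: The cut is C1′–C2′ of ring C, which is unfolded to a hexane-1,3,5-trione chain on C3. In the forward step base would induce aldol attack of the terminal methyl carbon of triketone A4 on the ketone next to C3, and dehydration with enolisation gives resorcinol A3.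
- In its favour: cyclisation of 1,3,5-triketones to 5-substituted resorcinols is a known, biomimetic reaction type. Ring C arrives with free phenols, so two ethers fewer must be cleaved at the end; on this point the alternative is better. A4 follows from an ester of the kind of A1 by acylation with a diketone dianion.
- Against it here: in A4 the C3 methine is α to a ketone, benzylic and β to O1. Under the basic conditions it can epimerise, open the dihydrofuran by E1cB elimination (loss of both stereocentres), or attack the distal ketone to give a spiro-cyclohexenone. O-cyclisation to a 4-pyranone is a further competitor, and the strong base needed to make A4 meets the same C3–H.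
- Comparison: on structure, the alternative builds ring C last on a finished core, whereas the chosen plan takes ring C from a commercial bromide and builds ring A and the furan together; the alternative still needs a separate furan-forming step. On mechanism, the alternative is ionic and precedented, which is better on precedent, but its conditions threaten both stereocentres, while the chosen cascade is neutral. On step economy the two should be about equal, because A3 still lacks the stilbene and needs ether cleavage.

Alternative 3: The cut is O1–C2. In the forward step the 4-hydroxy-3-methoxyphenylacetic acid unit of A6 would be oxidised; loss of CO2 gives a para-quinone methide at C2, and the neighbouring phenol of ring A adds to it to give A5.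
- In its favour: all three aryl rings come from commercial arenes and the assembly is convergent. Only C3 must be set by asymmetric synthesis; the acid-bearing carbon is stereoablative and C2 should form trans under control by C3, since phenol addition to quinone methides is reversible. Phenol trapping of para-quinone methides to give 2-aryl-dihydrobenzofurans is well known. The C5 ester serves the same olefination endgame, and the ester para to the ring A phenol protects that phenol from the oxidant. On convergence and probably on step count this alternative is the better one.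
- Against it here: generating the quinone methide by oxidative decarboxylation on so hindered a diarylethyl system is less secure than the trapping itself. The quinone methide has the C3–H next to it, and tautomerisation to a triarylethylene would erase the C3 centre. Two free phenols and three electron-rich rings face the oxidant. Five methyl ethers still need cleavage.
- Comparison: on structure, the alternative forms one C–O bond and one stereocentre late under thermodynamic control, whereas the chosen plan forms four C–C bonds and no stereocentre, both centres having been fixed early by reagent and substrate control; the chosen plan is better on certainty of configuration. On mechanism, the alternative is better precedented, and the chosen step is neutral but new. On step economy the alternative should be shorter.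

Key step: step 14

Remark (assumption for step 1): the ProPhenol enantiomer is taken to be the one whose zinc complex gives the R carbinol 3; the sense is confirmed on 3 before going on and the antipodal ligand is used if needed.

Remark on the structures: a check of 25 against 30 and 35 shows them consistent atom by atom (aryl groups trans; 2S,3S in 30 and 35; 6S,7S in 25, where the C6 descriptor differs from the 6R of 23 only because the diazo carbon outranks the aryl group). No structure needs correction. Two design changes are made on the way to 25: the ethynyl ether is carried as its (E)-1,2-dichlorovinyl ether until the alkenyllithium has reacted, and 4-acetamidobenzenesulfonyl azide is used as the diazo donor.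

## Steps

Step 1
Reactants: 1 3,4-dimethoxybenzaldehyde; 2 ethyl propiolate
Product: 3 ethyl (4R)-4-(3,4-dimethoxyphenyl)-4-hydroxybut-2-ynoate
Conditions: ProPhenol (10 mol %), Me2Zn (3 equiv), 2 (3 equiv), Ph3PO (20 mol %), toluene, 4 °C; aq NH4Cl
Reagents that add atoms: none
Why: Catalytic asymmetric alkynylation of an aldehyde: the dinuclear zinc–ProPhenol complex holds the zinc acetylide of 2 and the aldehyde and delivers the alkynyl group to one face, which sets the future C2 centre (R here because the substituted alkynyl group outranks the aryl group); the aldehyde cannot enolise and the ynoate ester is a spectator.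

Step 2
Reactants: 3 ethyl (4R)-4-(3,4-dimethoxyphenyl)-4-hydroxybut-2-ynoate
Product: 5 (5S)-5-(3,4-dimethoxyphenyl)furan-2(5H)-one, via Z-hydroxy enoate 4 (not isolated)
Conditions: H2 (1 atm), Pd/CaCO3 poisoned with Pb(OAc)2, quinoline, EtOAc, rt; then pyridinium p-toluenesulfonate (cat.), CH2Cl2, rt
Reagents that add atoms: none
Why: Lindlar semi-hydrogenation gives the Z-enoate 4, in which hydroxyl and ester are cis, so lactonisation to the butenolide follows under weak acid; the stereocentre is not involved, and the weak acid avoids both ionisation of the electron-rich benzylic alcohol and base-induced racemisation of 5 through its 2-oxidofuran.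

Step 3
Reactants: 5 (5S)-5-(3,4-dimethoxyphenyl)furan-2(5H)-one; 6 1-bromo-3,5-dimethoxybenzene
Product: 9 (4R,5S)-5-(3,4-dimethoxyphenyl)-4-(3,5-dimethoxyphenyl)oxolan-2-one, via Grignard reagent 7 (not isolated), via silyl ketene acetal 8 (not isolated)
Conditions: 6, Mg, THF, 40 °C; then CuBr·SMe2 (20 mol %), Me3SiCl (2 equiv), 5, THF, −78 °C; aq NH4Cl
Reagents that add atoms: none
Why: Copper-catalysed 1,4-addition of aryl Grignard 7, accelerated by Me3SiCl, should place the new aryl group on the face of the butenolide anti to the C5 aryl group and so set the future C3 centre trans to C2 (substrate control); trapping as silyl ketene acetal 8 at −78 °C should outrun deprotonation at the acidic C5–H, and aqueous work-up returns the lactone.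

Step 4
Reactants: 9 (4R,5S)-5-(3,4-dimethoxyphenyl)-4-(3,5-dimethoxyphenyl)oxolan-2-one
Product: 10 (1S,2R)-1-(3,4-dimethoxyphenyl)-2-(3,5-dimethoxyphenyl)butane-1,4-diol
Conditions: LiAlH4, THF, 0 °C to rt; aq NaOH work-up
Reagents that add atoms: none
Why: Hydride reduction of the lactone to the 1,4-diol; neither stereocentre is α to the carbonyl group, so both are retained, and the aryl methyl ethers are inert.

Step 5
Reactants: 10 (1S,2R)-1-(3,4-dimethoxyphenyl)-2-(3,5-dimethoxyphenyl)butane-1,4-diol
Product: 11 (1S,2R)-4-[(tert-butyldiphenylsilyl)oxy]-1-(3,4-dimethoxyphenyl)-2-(3,5-dimethoxyphenyl)butan-1-ol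
Conditions: t-BuPh2SiCl (1.05 equiv), imidazole, CH2Cl2, 0 °C
Reagents that add atoms: tert-butyl(chloro)diphenylsilane, CC(C)(C)[Si](Cl)(c1ccccc1)c1ccccc1
Why: Silylation distinguishes the unhindered primary alcohol from the secondary benzylic alcohol beside the aryl-bearing carbon; the bulky silyl group is chosen because it should neither migrate nor be lost under KH in step 6.

Step 6
Reactants: 11 (1S,2R)-4-[(tert-butyldiphenylsilyl)oxy]-1-(3,4-dimethoxyphenyl)-2-(3,5-dimethoxyphenyl)butan-1-ol
Product: 12 tert-butyl{[(3R,4S)-4-{[(E)-1,2-dichloroethenyl]oxy}-4-(3,4-dimethoxyphenyl)-3-(3,5-dimethoxyphenyl)butyl]oxy}diphenylsilane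
Conditions: KH (2 equiv), THF, 0 °C to rt; Cl2C=CHCl, −50 °C to rt
Reagents that add atoms: trichloroethylene, ClC=C(Cl)Cl
Why: Dichlorovinyl ether synthesis: the potassium alkoxide dehydrochlorinates trichloroethylene to dichloroacetylene and adds to it anti, giving the (E)-1,2-dichlorovinyl ether, a robust masked ethynyl ether; the C–O bond at the stereocentre is not broken, so C2 keeps its configuration.

Step 7
Reactants: 12 tert-butyl{[(3R,4S)-4-{[(E)-1,2-dichloroethenyl]oxy}-4-(3,4-dimethoxyphenyl)-3-(3,5-dimethoxyphenyl)butyl]oxy}diphenylsilane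
Product: 13 (3R,4S)-4-{[(E)-1,2-dichloroethenyl]oxy}-4-(3,4-dimethoxyphenyl)-3-(3,5-dimethoxyphenyl)butan-1-ol
Conditions: Bu4NF, THF, rt
Reagents that add atoms: none
Why: Fluoride cleavage of the silyl ether; the dichlorovinyl ether is inert to fluoride.

Step 8
Reactants: 13 (3R,4S)-4-{[(E)-1,2-dichloroethenyl]oxy}-4-(3,4-dimethoxyphenyl)-3-(3,5-dimethoxyphenyl)butan-1-ol
Product: 14 (3R,4S)-4-{[(E)-1,2-dichloroethenyl]oxy}-4-(3,4-dimethoxyphenyl)-3-(3,5-dimethoxyphenyl)butanal
Conditions: Dess–Martin periodinane, pyridine, CH2Cl2, 0 °C to rt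
Reagents that add atoms: none
Why: Dess–Martin oxidation under buffered conditions gives the aldehyde; the nearest stereocentre is β to the carbonyl group and cannot epimerise.

Step 9
Reactants: 15 prop-2-yn-1-ol
Product: 16 triisopropyl(prop-2-yn-1-yloxy)silane
Conditions: i-Pr3SiCl, imidazole, CH2Cl2, rt
Reagents that add atoms: chlorotriisopropylsilane, CC(C)[Si](Cl)(C(C)C)C(C)C
Why: Standard silylation of a primary alcohol; the triisopropylsilyl ether is chosen because it withstands organolithium reagents, amide base and the ketene cascade.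

Step 10
Reactants: 16 triisopropyl(prop-2-yn-1-yloxy)silane
Product: 18 {[(2E)-3-iodoprop-2-en-1-yl]oxy}triisopropylsilane, via alkenylzirconocene chloride 17 (not isolated)
Conditions: Cp2Zr(H)Cl, THF, rt; then I2, 0 °C
Reagents that add atoms: iodine, [I][I]
Why: Hydrozirconation adds Zr–H syn across the terminal alkyne with zirconium on the terminal carbon, and iodinolysis of the C–Zr bond proceeds with retention, which should give only the (E)-alkenyl iodide.

Step 11
Reactants: 18 {[(2E)-3-iodoprop-2-en-1-yl]oxy}triisopropylsilane; 14 (3R,4S)-4-{[(E)-1,2-dichloroethenyl]oxy}-4-(3,4-dimethoxyphenyl)-3-(3,5-dimethoxyphenyl)butanal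
Product: 22 (2E,6R,7S)-7-(3,4-dimethoxyphenyl)-6-(3,5-dimethoxyphenyl)-7-(ethynyloxy)-1-[(triisopropylsilyl)oxy]hept-2-en-4-ol (both C4 epimers), via alkenyllithium 19 (not isolated), via dichlorovinyl carbinol 20 (not isolated), via chloroethynyl ether 21 (not isolated)
Conditions: 18 (1.3 equiv), t-BuLi (2.6 equiv), Et2O, −78 °C; 14, THF, −78 °C; then n-BuLi (3 equiv), −78 to −40 °C; MeOH, −78 °C; aq NaHCO3
Reagents that add atoms: none
Why: Iodine–lithium exchange with retention gives alkenyllithium 19, whose 1,2-addition to the aldehyde should be much faster than attack on the dichlorovinyl ether (the new carbinol centre is uncontrolled and is oxidised in step 12). With the carbonyl group now an alkoxide (20), n-BuLi removes the vinyl proton, chloride is lost to give chloroalkyne 21, and chlorine–lithium exchange then methanol quench give the terminal ethynyl ether. Making the acidic ≡C–H only after the last organolithium step removes the conflict between an alkenyllithium and an ethynyl ether.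

Step 12
Reactants: 22 (2E,6R,7S)-7-(3,4-dimethoxyphenyl)-6-(3,5-dimethoxyphenyl)-7-(ethynyloxy)-1-[(triisopropylsilyl)oxy]hept-2-en-4-ol
Product: 23 (2E,6R,7S)-7-(3,4-dimethoxyphenyl)-6-(3,5-dimethoxyphenyl)-7-(ethynyloxy)-1-[(triisopropylsilyl)oxy]hept-2-en-4-one
Conditions: MnO2 (excess), CH2Cl2, rt
Reagents that add atoms: none
Why: Allylic oxidation on the neutral MnO2 surface at room temperature should give the (E)-enone from both carbinol epimers, under conditions in which the acid- and heat-sensitive ethynyl ether should survive.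

Step 13
Reactants: 23 (2E,6R,7S)-7-(3,4-dimethoxyphenyl)-6-(3,5-dimethoxyphenyl)-7-(ethynyloxy)-1-[(triisopropylsilyl)oxy]hept-2-en-4-one
Product: 25 (2E,6S,7S)-5-diazo-7-(3,4-dimethoxyphenyl)-6-(3,5-dimethoxyphenyl)-7-(ethynyloxy)-1-[(triisopropylsilyl)oxy]hept-2-en-4-one, via trifluoroacetyl diketone 24 (not isolated)
Conditions: LiN(SiMe3)2 (1.05 equiv), THF, −78 °C; CF3CO2CH2CF3, −78 °C; then 4-acetamidobenzenesulfonyl azide, Et3N, H2O (1 equiv), MeCN, rt
Reagents that add atoms: 4-acetamidobenzenesulfonyl azide, CC(=O)Nc1ccc(cc1)S(=O)(=O)N=[N+]=[N-]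
Why: Detrifluoroacetylative diazo transfer: kinetic deprotonation at C5, the only α′ position, C-trifluoroacetylation to 24, then diazo transfer with loss of the trifluoroacetyl group as the sulfonamide gives the diazo enone. One equivalent of base at −78 °C should leave the less acidic ≡C–H alone, and C6 is not deprotonated, so both stereocentres are retained (the C6 descriptor changes to S only by priority).

Step 14
Reactants: 25 (2E,6S,7S)-5-diazo-7-(3,4-dimethoxyphenyl)-6-(3,5-dimethoxyphenyl)-7-(ethynyloxy)-1-[(triisopropylsilyl)oxy]hept-2-en-4-one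
Product: 30 (2S,3S)-2-(3,4-dimethoxyphenyl)-3-(3,5-dimethoxyphenyl)-5-{[(triisopropylsilyl)oxy]methyl}-2,3-dihydro-1-benzofuran-6-ol, via vinylketene 26 (not isolated), via bicyclic cyclobutenone 27 (not isolated), via dienylketene 28 (not isolated), via cyclohexadienone 29 (not isolated)
Conditions: hν (Pyrex-filtered medium-pressure Hg lamp or 365 nm LEDs), degassed toluene (0.005 M), 15 °C; then 80 °C, dark
Reagents that add atoms: none
Why: Proposed new method: irradiation of the s-cis diazo enone 25 should expel N2 with concerted 1,2-shift of the alkenyl group (forming C3a–C4) to give vinylketene 26; its electrophilic carbonyl carbon C6 is attacked by the nucleophilic unsubstituted alkyne carbon C7, and the enolate carbon C3a then closes onto the oxygen-bearing carbon C7a, a formal (2+2) cycloaddition that gives cyclobutenone 27 and closes the dihydrofuran in a 5-exo-dig sense through the three-atom tether C3–C2–O1. Four-electron electrocyclic opening of the strained 27 (breaking C3a–C6) gives dienylketene 28, in which the new C3a=C7a double bond lies inside the five-membered ring and so holds the ketene and the propenyl arm cis; six-electron electrocyclic closure (forming C5–C6) gives dienone 29, and tautomerisation to phenol 30 closes the benzene ring, driven by aromatisation. The closest known reaction type is the Danheiser benzannulation of vinylketenes, made by photochemical Wolff rearrangement of α-diazo enones, with alkoxyalkynes, which is known in its intermolecular form; delivery of the ynol ether through its own oxygen from the ketene α-carbon is the new element. No stereocentre is formed: C2 and C3 take no part in any bond change under neutral conditions, and the transient centres at C3a in 27 and C5 in 29 are erased. Regiochemistry (O1 on C7a, hydroxyl on C6, C7–H between) is secured twice, by the polarisation of the ynol ether and by the tether, which lets only the oxygen-bearing alkyne carbon reach C3a. Chemoselectivity needs the Wolff shift to beat 1,2-hydride shift from C3 and trapping to beat ketene dimerisation: light is used in place of heat, silver benzoate or Rh2(OAc)4 (the s-cis conformer loses N2 without a free carbene, and those metal catalysts would attack the ynol ether), the solution is dilute, and the mixture is kept near 15 °C until the ynol ether is consumed, so that its retro-ene and (3,3) pathways cannot compete, before warming completes the electrocyclic steps.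

Step 15
Reactants: 30 (2S,3S)-2-(3,4-dimethoxyphenyl)-3-(3,5-dimethoxyphenyl)-5-{[(triisopropylsilyl)oxy]methyl}-2,3-dihydro-1-benzofuran-6-ol
Product: 31 (2S,3S)-2-(3,4-dimethoxyphenyl)-3-(3,5-dimethoxyphenyl)-5-(hydroxymethyl)-2,3-dihydro-1-benzofuran-6-ol
Conditions: Bu4NF, THF, 0 °C; pH 7 buffer
Reagents that add atoms: none
Why: Fluoride cleavage of the benzylic silyl ether; neutral work-up avoids ortho-quinone methide formation from the salicyl alcohol, and C2 and C3 are untouched.

Step 16
Reactants: 31 (2S,3S)-2-(3,4-dimethoxyphenyl)-3-(3,5-dimethoxyphenyl)-5-(hydroxymethyl)-2,3-dihydro-1-benzofuran-6-ol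
Product: 32 (2S,3S)-2-(3,4-dimethoxyphenyl)-3-(3,5-dimethoxyphenyl)-6-hydroxy-2,3-dihydro-1-benzofuran-5-carbaldehyde
Conditions: MnO2, CH2Cl2, rt
Reagents that add atoms: none
Why: MnO2 oxidation of a benzylic alcohol activated by ortho and para oxygen substituents should stop at the salicylaldehyde, which is stabilised by its internal hydrogen bond.

Step 17
Reactants: 32 (2S,3S)-2-(3,4-dimethoxyphenyl)-3-(3,5-dimethoxyphenyl)-6-hydroxy-2,3-dihydro-1-benzofuran-5-carbaldehyde; 33 diethyl (3,5-dimethoxybenzyl)phosphonate
Product: 34 (2S,3S)-2-(3,4-dimethoxyphenyl)-3-(3,5-dimethoxyphenyl)-5-[(E)-2-(3,5-dimethoxyphenyl)ethenyl]-2,3-dihydro-1-benzofuran-6-ol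
Conditions: 33 (1.5 equiv), KOt-Bu (3.5 equiv), DMF, 0 °C to rt; aq NH4Cl
Reagents that add atoms: none
Why: Horner–Wadsworth–Emmons olefination with the semi-stabilised benzylphosphonate anion should give the (E)-stilbene; excess base keeps the C6 phenol as its phenoxide, which slows but should not prevent addition, and the base is too weak to deprotonate C3–H.

Step 18
Reactants: 34 (2S,3S)-2-(3,4-dimethoxyphenyl)-3-(3,5-dimethoxyphenyl)-5-[(E)-2-(3,5-dimethoxyphenyl)ethenyl]-2,3-dihydro-1-benzofuran-6-ol
Product: 35 5-[(E)-2-[(2S,3S)-2-(3,4-dihydroxyphenyl)-3-(3,5-dihydroxyphenyl)-6-hydroxy-2,3-dihydro-1-benzofuran-5-yl]ethenyl]benzene-1,3-diol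
Conditions: BBr3 (15 equiv), CH2Cl2, −78 to 0 °C; MeOH then H2O, −78 °C
Reagents that add atoms: none
Why: Lewis-acid ether cleavage: BBr3 complexes each ether oxygen and bromide attacks the methyl carbon (SN2), giving the hexaphenol after hydrolysis; C3 is not affected, and if C2–O1 ionises reversibly, re-closure should return the more stable trans isomer, so the (2S,3S) configuration is kept.

## Compound list

1 | 3,4-dimethoxybenzaldehyde | COc1ccc(C=O)cc1OC | starting material
2 | ethyl propiolate | CCOC(=O)C#C | starting material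
3 | ethyl (4R)-4-(3,4-dimethoxyphenyl)-4-hydroxybut-2-ynoate | CCOC(=O)C#C[C@H](O)c1ccc(OC)c(OC)c1 | intermediate
4 | ethyl (2Z,4S)-4-(3,4-dimethoxyphenyl)-4-hydroxybut-2-enoate | CCOC(=O)/C=C\[C@H](O)c1ccc(OC)c(OC)c1 | intermediate (not isolated)
5 | (5S)-5-(3,4-dimethoxyphenyl)furan-2(5H)-one | O=C1C=C[C@@H](c2ccc(OC)c(OC)c2)O1 | intermediate
6 | 1-bromo-3,5-dimethoxybenzene | COc1cc(Br)cc(OC)c1 | starting material
7 | (3,5-dimethoxyphenyl)magnesium bromide | COc1cc([Mg]Br)cc(OC)c1 | intermediate (not isolated)
8 | {[(4R,5S)-5-(3,4-dimethoxyphenyl)-4-(3,5-dimethoxyphenyl)-4,5-dihydrofuran-2-yl]oxy}trimethylsilane | C[Si](C)(C)OC1=C[C@H](c2cc(OC)cc(OC)c2)[C@@H](c2ccc(OC)c(OC)c2)O1 | intermediate (not isolated)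
9 | (4R,5S)-5-(3,4-dimethoxyphenyl)-4-(3,5-dimethoxyphenyl)oxolan-2-one (trans) | O=C1C[C@H](c2cc(OC)cc(OC)c2)[C@@H](c2ccc(OC)c(OC)c2)O1 | intermediate
10 | (1S,2R)-1-(3,4-dimethoxyphenyl)-2-(3,5-dimethoxyphenyl)butane-1,4-diol | OCC[C@H](c1cc(OC)cc(OC)c1)[C@H](O)c1ccc(OC)c(OC)c1 | intermediate
11 | (1S,2R)-4-[(tert-butyldiphenylsilyl)oxy]-1-(3,4-dimethoxyphenyl)-2-(3,5-dimethoxyphenyl)butan-1-ol | CC(C)(C)[Si](OCC[C@H](c1cc(OC)cc(OC)c1)[C@H](O)c1ccc(OC)c(OC)c1)(c1ccccc1)c1ccccc1 | intermediate
12 | tert-butyl{[(3R,4S)-4-{[(E)-1,2-dichloroethenyl]oxy}-4-(3,4-dimethoxyphenyl)-3-(3,5-dimethoxyphenyl)butyl]oxy}diphenylsilane | CC(C)(C)[Si](OCC[C@H](c1cc(OC)cc(OC)c1)[C@H](O/C(Cl)=C\Cl)c1ccc(OC)c(OC)c1)(c1ccccc1)c1ccccc1 | intermediate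
13 | (3R,4S)-4-{[(E)-1,2-dichloroethenyl]oxy}-4-(3,4-dimethoxyphenyl)-3-(3,5-dimethoxyphenyl)butan-1-ol | OCC[C@H](c1cc(OC)cc(OC)c1)[C@H](O/C(Cl)=C\Cl)c1ccc(OC)c(OC)c1 | intermediate
14 | (3R,4S)-4-{[(E)-1,2-dichloroethenyl]oxy}-4-(3,4-dimethoxyphenyl)-3-(3,5-dimethoxyphenyl)butanal | O=CC[C@H](c1cc(OC)cc(OC)c1)[C@H](O/C(Cl)=C\Cl)c1ccc(OC)c(OC)c1 | intermediate
15 | prop-2-yn-1-ol | C#CCO | starting material
16 | triisopropyl(prop-2-yn-1-yloxy)silane | C#CCO[Si](C(C)C)(C(C)C)C(C)C | intermediate
17 | chlorobis(cyclopentadienyl)[(1E)-3-(triisopropylsilyloxy)prop-1-en-1-yl]zirconium | CC(C)[Si](OC/C=C/[Zr](Cl)(C1C=CC=C1)C1C=CC=C1)(C(C)C)C(C)C | intermediate (not isolated)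
18 | {[(2E)-3-iodoprop-2-en-1-yl]oxy}triisopropylsilane | CC(C)[Si](OC/C=C/I)(C(C)C)C(C)C | intermediate
19 | [(1E)-3-(triisopropylsilyloxy)prop-1-en-1-yl]lithium | CC(C)[Si](OC/C=C/[Li])(C(C)C)C(C)C | intermediate (not isolated)
20 | (2E,6R,7S)-7-{[(E)-1,2-dichloroethenyl]oxy}-7-(3,4-dimethoxyphenyl)-6-(3,5-dimethoxyphenyl)-1-[(triisopropylsilyl)oxy]hept-2-en-4-ol (C4 epimers, present as lithium alkoxide) | CC(C)[Si](OC/C=C/C(O)C[C@H](c1cc(OC)cc(OC)c1)[C@H](O/C(Cl)=C\Cl)c1ccc(OC)c(OC)c1)(C(C)C)C(C)C | intermediate (not isolated)
21 | (2E,6R,7S)-7-[(chloroethynyl)oxy]-7-(3,4-dimethoxyphenyl)-6-(3,5-dimethoxyphenyl)-1-[(triisopropylsilyl)oxy]hept-2-en-4-ol (C4 epimers, present as lithium alkoxide) | CC(C)[Si](OC/C=C/C(O)C[C@H](c1cc(OC)cc(OC)c1)[C@H](OC#CCl)c1ccc(OC)c(OC)c1)(C(C)C)C(C)C | intermediate (not isolated)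
22 | (2E,6R,7S)-7-(3,4-dimethoxyphenyl)-6-(3,5-dimethoxyphenyl)-7-(ethynyloxy)-1-[(triisopropylsilyl)oxy]hept-2-en-4-ol (C4 epimers) | CC(C)[Si](OC/C=C/C(O)C[C@H](c1cc(OC)cc(OC)c1)[C@H](OC#C)c1ccc(OC)c(OC)c1)(C(C)C)C(C)C | intermediate
23 | (2E,6R,7S)-7-(3,4-dimethoxyphenyl)-6-(3,5-dimethoxyphenyl)-7-(ethynyloxy)-1-[(triisopropylsilyl)oxy]hept-2-en-4-one | CC(C)[Si](OC/C=C/C(=O)C[C@H](c1cc(OC)cc(OC)c1)[C@H](OC#C)c1ccc(OC)c(OC)c1)(C(C)C)C(C)C | intermediate
24 | (2E,6R,7S)-7-(3,4-dimethoxyphenyl)-6-(3,5-dimethoxyphenyl)-7-(ethynyloxy)-5-(trifluoroacetyl)-1-[(triisopropylsilyl)oxy]hept-2-en-4-one (C5 epimers and enol forms) | CC(C)[Si](OC/C=C/C(=O)C(C(=O)C(F)(F)F)[C@H](c1cc(OC)cc(OC)c1)[C@H](OC#C)c1ccc(OC)c(OC)c1)(C(C)C)C(C)C | intermediate (not isolated)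
25 | (2E,6S,7S)-5-diazo-7-(3,4-dimethoxyphenyl)-6-(3,5-dimethoxyphenyl)-7-(ethynyloxy)-1-[(triisopropylsilyl)oxy]hept-2-en-4-one | CC(C)[Si](OC/C=C/C(=O)C(=[N+]=[N-])[C@H](c1cc(OC)cc(OC)c1)[C@H](OC#C)c1ccc(OC)c(OC)c1)(C(C)C)C(C)C | intermediate
26 | (3E)-2-[(1S,2S)-2-(3,4-dimethoxyphenyl)-1-(3,5-dimethoxyphenyl)-2-(ethynyloxy)ethyl]-5-[(triisopropylsilyl)oxy]penta-1,3-dien-1-one | CC(C)[Si](OC/C=C/C(=C=O)[C@H](c1cc(OC)cc(OC)c1)[C@H](OC#C)c1ccc(OC)c(OC)c1)(C(C)C)C(C)C | intermediate (not isolated)
27 | (3S,4S)-3-(3,4-dimethoxyphenyl)-4-(3,5-dimethoxyphenyl)-5-[(1E)-3-(triisopropylsilyloxy)prop-1-en-1-yl]-2-oxabicyclo[3.2.0]hept-1(7)-en-6-one (C5 not assigned) | CC(C)[Si](OC/C=C/C12C(=O)C=C1O[C@H](c1ccc(OC)c(OC)c1)[C@H]2c1cc(OC)cc(OC)c1)(C(C)C)C(C)C | intermediate (not isolated)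
28 | 2-{(4S,5S)-5-(3,4-dimethoxyphenyl)-4-(3,5-dimethoxyphenyl)-3-[(1E)-3-(triisopropylsilyloxy)prop-1-en-1-yl]-4,5-dihydrofuran-2-yl}ethen-1-one | CC(C)[Si](OC/C=C/C1=C(C=C=O)O[C@H](c2ccc(OC)c(OC)c2)[C@H]1c1cc(OC)cc(OC)c1)(C(C)C)C(C)C | intermediate (not isolated)
29 | (2S,3S)-2-(3,4-dimethoxyphenyl)-3-(3,5-dimethoxyphenyl)-5-{[(triisopropylsilyl)oxy]methyl}-3,5-dihydro-1-benzofuran-6(2H)-one (C5 epimers) | CC(C)[Si](OCC1C=C2C(=CC1=O)O[C@H](c1ccc(OC)c(OC)c1)[C@H]2c1cc(OC)cc(OC)c1)(C(C)C)C(C)C | intermediate (not isolated)
30 | (2S,3S)-2-(3,4-dimethoxyphenyl)-3-(3,5-dimethoxyphenyl)-5-{[(triisopropylsilyl)oxy]methyl}-2,3-dihydro-1-benzofuran-6-ol | CC(C)[Si](OCc1cc2c(cc1O)O[C@H](c1ccc(OC)c(OC)c1)[C@H]2c1cc(OC)cc(OC)c1)(C(C)C)C(C)C | intermediate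
31 | (2S,3S)-2-(3,4-dimethoxyphenyl)-3-(3,5-dimethoxyphenyl)-5-(hydroxymethyl)-2,3-dihydro-1-benzofuran-6-ol | OCc1cc2c(cc1O)O[C@H](c1ccc(OC)c(OC)c1)[C@H]2c1cc(OC)cc(OC)c1 | intermediate
32 | (2S,3S)-2-(3,4-dimethoxyphenyl)-3-(3,5-dimethoxyphenyl)-6-hydroxy-2,3-dihydro-1-benzofuran-5-carbaldehyde | O=Cc1cc2c(cc1O)O[C@H](c1ccc(OC)c(OC)c1)[C@H]2c1cc(OC)cc(OC)c1 | intermediate
33 | diethyl (3,5-dimethoxybenzyl)phosphonate | CCOP(=O)(Cc1cc(OC)cc(OC)c1)OCC | starting material
34 | (2S,3S)-2-(3,4-dimethoxyphenyl)-3-(3,5-dimethoxyphenyl)-5-[(E)-2-(3,5-dimethoxyphenyl)ethenyl]-2,3-dihydro-1-benzofuran-6-ol | COc1cc(OC)cc(/C=C/c2cc3c(cc2O)O[C@H](c2ccc(OC)c(OC)c2)[C@H]3c2cc(OC)cc(OC)c2)c1 | intermediate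
35 | 5-[(E)-2-[(2S,3S)-2-(3,4-dihydroxyphenyl)-3-(3,5-dihydroxyphenyl)-6-hydroxy-2,3-dihydro-1-benzofuran-5-yl]ethenyl]benzene-1,3-diol | Oc1cc(O)cc(/C=C/c2cc3c(cc2O)O[C@H](c2ccc(O)c(O)c2)[C@H]3c2cc(O)cc(O)c2)c1 | target

## Step count and least certain steps

Total: 18 steps. Longest linear sequence: 16 steps (steps 1 to 8 and 11 to 18); steps 9 and 10 are the side branch to 18.

Step 14 (key step, new method).
- What may go wrong: the tethered ynol ether may fail to reach the ketene because the bicyclic cyclobutenone is strained, so that ketene dimerisation or adventitious trapping takes over; hydride shift from C3 may occur in a carbene pathway; the ynol ether may fragment thermally before it is trapped.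
- Fallback (known chemistry, intermolecular benzannulation followed by cationic ring closure): it sets out from 9 and 18 and comes back to the route at 32. Lactone 9 is treated at −78 °C with alkenyllithium 19 (from 18) to give, after mono-addition, the hydroxy enone (2E,6R,7S)-7-(3,4-dimethoxyphenyl)-6-(3,5-dimethoxyphenyl)-7-hydroxy-1-[(triisopropylsilyl)oxy]hept-2-en-4-one F1. O-Methylation with Me3OBF4 and 1,8-bis(dimethylamino)naphthalene gives the 7-methoxy enone F2, and the diazo transfer of step 13 gives the 7-methoxy diazo enone F3. Irradiation of F3 with an excess of tert-butyl ethynyl ether F4 (from tert-butanol by KH and trichloroethylene, then n-BuLi), then warming, is the known intermolecular benzannulation and should give, with the same regiochemistry, the tert-butoxy phenol F5. Bu4NF gives the hydroxymethyl phenol F6 and MnO2 the tert-butoxy salicylaldehyde F7. CF3CO2H in CH2Cl2 at 0 °C then removes the tert-butyl group and ionises the benzylic methyl ether, and the freed phenol closes O1–C2 trans to the C3 aryl group to give 32. In this fallback C2 is formed under control by C3, and loss of the C3 proton from the cation is the process to watch.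

Step 13.
- What may go wrong: deprotonation and C-acylation at the ethynyl terminus may compete with enolate formation; deprotonation at the γ-position may occur; the diazo group may add slowly to the tethered alkyne on standing, so 25 is used at once.
- Fallback (neutral enaminone activation in place of an enolate): it sets out from 23 and comes back at 25. Enone 23 is warmed (THF, 45 °C) with tert-butoxybis(dimethylamino)methane to give the 5-[(dimethylamino)methylidene] enone F8. 4-Acetamidobenzenesulfonyl azide in MeCN (0 °C to rt) then transfers the diazo group, with loss of the sulfonylformamidine, to give 25.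

Step 11.
- What may go wrong: attack of the alkenyllithium on the dichlorovinyl ether before the aldehyde is consumed would produce a lithium alkynyl ether that can add to the aldehyde; elimination may be incomplete; excess n-BuLi may lithiate the dimethoxyarenes.
- Fallback (unmask first, then a non-basic organochromium coupling): it sets out from 12 and comes back at 22. n-BuLi (−78 to −40 °C, MeOH quench) converts 12 to the silyl-protected ethynyl ether F9. Bu4NF gives the ethynyl ether alcohol F10, and Dess–Martin periodinane with pyridine gives the ethynyl ether aldehyde F11. Nozaki–Hiyama–Kishi coupling of F11 with 18 (CrCl2 in excess, NiCl2 cat., DMF) should give 22, because the alkenylchromium reagent is not basic enough to remove the ≡C–H.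

Step 18.
- What may go wrong: ionisation of C2–O1 followed by Friedel–Crafts-type oligomerisation; addition of HBr to the stilbene during the quench; incomplete cleavage of the catechol diether.
- Fallback (ether cleavage before the stilbene exists, then silyl protection): it sets out from 32 and comes back at 35. BBr3 acts on 32, where the formyl group lowers the donor strength of O1 and no alkene is present, to give the pentahydroxy aldehyde F12. t-BuMe2SiCl and imidazole give the penta-silyl aldehyde F13. Olefination with the silyl-protected phosphonate F14 (from the corresponding benzyl bromide by a Michaelis–Arbuzov reaction) and NaN(SiMe3)2 gives the hepta-silyl stilbene F15. Bu4NF buffered with AcOH then gives 35.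

## Further compounds

F1 | step 14 | (2E,6R,7S)-7-(3,4-dimethoxyphenyl)-6-(3,5-dimethoxyphenyl)-7-hydroxy-1-[(triisopropylsilyl)oxy]hept-2-en-4-one | CC(C)[Si](OC/C=C/C(=O)C[C@H](c1cc(OC)cc(OC)c1)[C@H](O)c1ccc(OC)c(OC)c1)(C(C)C)C(C)C
F2 | step 14 | (2E,6R,7S)-7-(3,4-dimethoxyphenyl)-6-(3,5-dimethoxyphenyl)-7-methoxy-1-[(triisopropylsilyl)oxy]hept-2-en-4-one | CC(C)[Si](OC/C=C/C(=O)C[C@H](c1cc(OC)cc(OC)c1)[C@H](OC)c1ccc(OC)c(OC)c1)(C(C)C)C(C)C
F3 | step 14 | (2E,6S,7S)-5-diazo-7-(3,4-dimethoxyphenyl)-6-(3,5-dimethoxyphenyl)-7-methoxy-1-[(triisopropylsilyl)oxy]hept-2-en-4-one | CC(C)[Si](OC/C=C/C(=O)C(=[N+]=[N-])[C@H](c1cc(OC)cc(OC)c1)[C@H](OC)c1ccc(OC)c(OC)c1)(C(C)C)C(C)C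
F4 | step 14 | tert-butyl ethynyl ether | CC(C)(C)OC#C
F5 | step 14 | 5-tert-butoxy-4-[(1S,2S)-2-(3,4-dimethoxyphenyl)-1-(3,5-dimethoxyphenyl)-2-methoxyethyl]-2-{[(triisopropylsilyl)oxy]methyl}phenol | CC(C)[Si](OCc1cc(c(OC(C)(C)C)cc1O)[C@H](c1cc(OC)cc(OC)c1)[C@H](OC)c1ccc(OC)c(OC)c1)(C(C)C)C(C)C
F6 | step 14 | 5-tert-butoxy-4-[(1S,2S)-2-(3,4-dimethoxyphenyl)-1-(3,5-dimethoxyphenyl)-2-methoxyethyl]-2-(hydroxymethyl)phenol | OCc1cc(c(OC(C)(C)C)cc1O)[C@H](c1cc(OC)cc(OC)c1)[C@H](OC)c1ccc(OC)c(OC)c1
F7 | step 14 | 4-tert-butoxy-5-[(1S,2S)-2-(3,4-dimethoxyphenyl)-1-(3,5-dimethoxyphenyl)-2-methoxyethyl]-2-hydroxybenzaldehyde | O=Cc1cc(c(OC(C)(C)C)cc1O)[C@H](c1cc(OC)cc(OC)c1)[C@H](OC)c1ccc(OC)c(OC)c1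
F8 | step 13 | (2E,6S,7S)-5-[(dimethylamino)methylidene]-7-(3,4-dimethoxyphenyl)-6-(3,5-dimethoxyphenyl)-7-(ethynyloxy)-1-[(triisopropylsilyl)oxy]hept-2-en-4-one (enamine geometry not assigned) | CC(C)[Si](OC/C=C/C(=O)C(=CN(C)C)[C@H](c1cc(OC)cc(OC)c1)[C@H](OC#C)c1ccc(OC)c(OC)c1)(C(C)C)C(C)C
F9 | step 11 | tert-butyl{[(3R,4S)-4-(3,4-dimethoxyphenyl)-3-(3,5-dimethoxyphenyl)-4-(ethynyloxy)butyl]oxy}diphenylsilane | CC(C)(C)[Si](OCC[C@H](c1cc(OC)cc(OC)c1)[C@H](OC#C)c1ccc(OC)c(OC)c1)(c1ccccc1)c1ccccc1
F10 | step 11 | (3R,4S)-4-(3,4-dimethoxyphenyl)-3-(3,5-dimethoxyphenyl)-4-(ethynyloxy)butan-1-ol | OCC[C@H](c1cc(OC)cc(OC)c1)[C@H](OC#C)c1ccc(OC)c(OC)c1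
F11 | step 11 | (3R,4S)-4-(3,4-dimethoxyphenyl)-3-(3,5-dimethoxyphenyl)-4-(ethynyloxy)butanal | O=CC[C@H](c1cc(OC)cc(OC)c1)[C@H](OC#C)c1ccc(OC)c(OC)c1
F12 | step 18 | (2S,3S)-2-(3,4-dihydroxyphenyl)-3-(3,5-dihydroxyphenyl)-6-hydroxy-2,3-dihydro-1-benzofuran-5-carbaldehyde | O=Cc1cc2c(cc1O)O[C@H](c1ccc(O)c(O)c1)[C@H]2c1cc(O)cc(O)c1
F13 | step 18 | (2S,3S)-2-{3,4-bis[(tert-butyldimethylsilyl)oxy]phenyl}-3-{3,5-bis[(tert-butyldimethylsilyl)oxy]phenyl}-6-[(tert-butyldimethylsilyl)oxy]-2,3-dihydro-1-benzofuran-5-carbaldehyde | O=Cc1cc2c(cc1O[Si](C)(C)C(C)(C)C)O[C@H](c1ccc(O[Si](C)(C)C(C)(C)C)c(O[Si](C)(C)C(C)(C)C)c1)[C@H]2c1cc(O[Si](C)(C)C(C)(C)C)cc(O[Si](C)(C)C(C)(C)C)c1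
F14 | step 18 | diethyl {3,5-bis[(tert-butyldimethylsilyl)oxy]benzyl}phosphonate | CCOP(=O)(Cc1cc(O[Si](C)(C)C(C)(C)C)cc(O[Si](C)(C)C(C)(C)C)c1)OCC
F15 | step 18 | (2S,3S)-5-[(E)-2-{3,5-bis[(tert-butyldimethylsilyl)oxy]phenyl}ethenyl]-2-{3,4-bis[(tert-butyldimethylsilyl)oxy]phenyl}-3-{3,5-bis[(tert-butyldimethylsilyl)oxy]phenyl}-6-[(tert-butyldimethylsilyl)oxy]-2,3-dihydro-1-benzofuran | CC(C)(C)[Si](C)(C)Oc1cc(O[Si](C)(C)C(C)(C)C)cc(/C=C/c2cc3c(cc2O[Si](C)(C)C(C)(C)C)O[C@H](c2ccc(O[Si](C)(C)C(C)(C)C)c(O[Si](C)(C)C(C)(C)C)c2)[C@H]3c2cc(O[Si](C)(C)C(C)(C)C)cc(O[Si](C)(C)C(C)(C)C)c2)c1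
A1 | alternative 1 | methyl (2S,3S)-5-bromo-2-(3,4-dimethoxyphenyl)-6-methoxy-2,3-dihydro-1-benzofuran-3-carboxylate | Brc1cc2c(cc1OC)O[C@H](c1ccc(OC)c(OC)c1)[C@H]2C(=O)OC
A2 | alternative 1 | (2R)-6-bromo-3-diazo-2-(3,4-dimethoxyphenyl)-7-methoxy-2,3-dihydro-4H-1-benzopyran-4-one | COc1cc2O[C@H](c3ccc(OC)c(OC)c3)C(=[N+]=[N-])C(=O)c2cc1Br
A3 | alternative 2 | 5-[(2S,3S)-5-bromo-2-(3,4-dimethoxyphenyl)-6-methoxy-2,3-dihydro-1-benzofuran-3-yl]benzene-1,3-diol | Brc1cc2c(cc1OC)O[C@H](c1ccc(OC)c(OC)c1)[C@H]2c1cc(O)cc(O)c1
A4 | alternative 2 | 1-[(2S,3S)-5-bromo-2-(3,4-dimethoxyphenyl)-6-methoxy-2,3-dihydro-1-benzofuran-3-yl]hexane-1,3,5-trione | Brc1cc2c(cc1OC)O[C@H](c1ccc(OC)c(OC)c1)[C@H]2C(=O)CC(=O)CC(C)=O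
A5 | alternative 3 | methyl (2S,3S)-3-(3,5-dimethoxyphenyl)-2-(4-hydroxy-3-methoxyphenyl)-6-methoxy-2,3-dihydro-1-benzofuran-5-carboxylate | COC(=O)c1cc2c(cc1OC)O[C@H](c1ccc(O)c(OC)c1)[C@H]2c1cc(OC)cc(OC)c1
A6 | alternative 3 | (3S)-3-(3,5-dimethoxyphenyl)-2-(4-hydroxy-3-methoxyphenyl)-3-[2-hydroxy-4-methoxy-5-(methoxycarbonyl)phenyl]propanoic acid (C2 not assigned) | COC(=O)c1cc(c(O)cc1OC)[C@H](c1cc(OC)cc(OC)c1)C(C(=O)O)c1ccc(O)c(OC)c1
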